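Readings and results come from a simulation for an exercise; the scatter is artificial.

Alder holds more free catalyst than elm, but elm stays warm for longer. Which flask makes more product?

| setting | south-east | south | east | alder | elm |
|---|---|---|---|---|---|
| substrate | 21 mM | 21 mM | 21 mM | 21 mM | 21 mM |
| free catalyst | 3.7 mol% | 5.8 mol% | 5.1 mol% | 6.9 mol% | 5 mol% |
| temperature | −30 °C | −8 °C | −30 °C |  |  |
| remark | run made earlier | run made earlier | run made earlier | at 0 °C until 80 min, from then on at −40 °C | at 0 °C throughout |
| time |  |  |  | 4.0 h | 4.0 h |

south-east run (percent of the substrate charged)

| time / h | product / % | substrate / % |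
|---|---|---|
| 0.667 | 0 | 98 |
| 1.33 | 0 | 100 |
| 2.00 | 0 | 100 |
| 4.00 | 4 | 100 |
| 8.00 | 3 | 95 |

south run (percent of the substrate charged)

| time / min | product / % | substrate / % |
|---|---|---|
| 10.0 | 0 | 98 |
| 20.0 | 4 | 97 |
| 30.0 | 4 | 96 |
| 60.0 | 8 | 92 |
| 120 | 16 | 86 |

east run (percent of the substrate charged)

| time / h | product / % | substrate / % |
|---|---|---|
| 2.00 | 2 | 96 |
| 4.00 | 3 | 98 |
| 6.00 | 1 | 98 |
| 8.00 | 4 | 94 |

(readings scatter by 1.5 percentage points)

- the winner by amount of product, in percent of the substrate charged; "neither" if no more than 2 percentage points parts them (alder / elm / neither)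
- how much product is there at the end, in percent of the substrate charged: alder
- how much product is there at the end, in percent of the substrate charged: elm

- steps under discussion: substrate + free catalyst -> catalyst intermediate A; catalyst intermediate A -> catalyst intermediate B; catalyst intermediate B <-> free catalyst + product

Start with a rate per unit of catalyst. Substrate reacts by meeting free catalyst, so if free catalyst stays constant, substrate falls pseudo-first-order. Define τ = −ln(fraction of substrate unconverted)/(x t), with x the loading and t the time, and take the conversion from the product readings. The south run reads 1.50 h⁻¹ and the east run 0.100 h⁻¹, a noisy reading: it rests on 4% of product, read to 1.5 percentage points. Continuing the same factor per degree up to 0 °C gives 4.03 h⁻¹.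

Now fold the givens into one number, the turnover budget D = x τ t, taken over the warm time. In this reckoning substrate left is e^−D, and the rest is counted as product.

| flask | warm time | D | reckoned product |
|---|---|---|---|
| alder | 80 min | 0.370 | 31.0% |
| elm | 4.0 h | 0.805 | 55.3% |

Even reckoned at the −30 °C rate, alder's cold stretch adds 0.0184 to D, less than its warm budget, so in this reckoning elm leads.

Is one number enough? D assumes that catalyst stays free. The south run's product read twice as much at its last reading as at the one before, with twice the time. But that 16% is the highest product read, and it is less than the 55.3% reckoned for elm. Free catalyst can also recombine with product, so I take both figures as high.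

The forecast gives 28% for alder, below my figure, and 55% for elm, level with mine: “Elm should win”.

The flasks give 22.2% in alder and 39.7% in elm, so elm makes more.

    substrate + free catalyst → catalyst intermediate A (k = 220 L mol⁻¹ h⁻¹, Ea = 58.0 kJ mol⁻¹)
    catalyst intermediate A → catalyst intermediate B (k = 650 h⁻¹, Ea = 67.0 kJ mol⁻¹)
    catalyst intermediate B ⇌ free catalyst + product (K = 0.0100 M, k = 14.0 h⁻¹, Ea = 84.0 kJ mol⁻¹, ΔH = −18.0 kJ mol⁻¹)
    (constants at 0 °C)

In elm at 4.00 h, catalyst intermediate B and free catalyst + product relax towards each other with a half-life of 1.58 min, short against the 4.0 h of the run, and at that moment catalyst intermediate B holds 50.4% of the catalyst charged and free catalyst 49.4%. Elm's product corresponds to D = 0.505, which is 0.627 of the reckoned 0.805. For the neighbour of elm charged with 1.2 mol%, D is 0.193, which gives 17.6% of product. That flask makes 13.8%.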